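Ring A is numbered C1 (OCH3), C2 (H), C3 (OH), C4 (bearing the CH2 to ring C), C5 (bearing the CH2CH2 to ring B), C6 (H). The feature that allows the key step is that C1 is an oxygen-bearing carbon between two CH carbons (C2, C6) while the second oxygen sits on C3 beside the fully substituted C4: the pattern left by an inserted CO (C1) and an ester shifted from C4 to C3.
Retrosynthesis: after removal of the two benzyl ethers, the C3 pivalate and the C1 O-methyl group, ring A is cut at C1–C2 and C1–C6 into carbon monoxide and an open-chain 3-pivaloyloxy-1,4-enyne. The enyne is cut at C3–C4 (ethynyl Grignard reagent plus α-methylene ketone), the ketone at C4–C5 (Weinreb amide of the ring C acetic acid plus an alkenyllithium), and the alkenyl bromide at the central bond of the two-carbon bridge (ring B benzyl Grignard reagent plus 2,3-dibromopropene).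
Forward: rings B and C are bought as benzyl ethers and the chain is joined in the order bridge bond, C4–C5, C3–C4. Ring A is the only ring made, by the carbonylative (5+1) closure, followed by O-methylation at C1, pivalate removal at C3 and hydrogenolysis.
Stereochemistry: the target is achiral; the one stereocentre on the way (the racemic carbinol carbon of the enyne) becomes the planar C4 on aromatisation, so nothing needs control.

Key step: step 5

Remark on the chemistry: 2-(benzyloxy)benzyl chloride is treated as a purchasable compound (otherwise one step from 2-(benzyloxy)benzyl alcohol with SOCl2), and every compound carrying the carbinol stereocentre is racemic.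

Step 1
Reactants: 1 2-(benzyloxy)benzyl chloride; 2 2,3-dibromoprop-1-ene
Product: 4 1-(benzyloxy)-2-(3-bromobut-3-en-1-yl)benzene, via benzylic Grignard reagent 3 (not isolated)
Conditions: Mg, Et2O, 0 °C to rt; then 2, Et2O/THF, 0 °C to rt
Reagents that add atoms: none
Why: Formation of the benzylic Grignard reagent and its allylic substitution on 2,3-dibromopropene (SN2 and SN2′ give the same product) is a standard entry to 2-bromo-1-alkenes, the vinylic C–Br bond and the aryl benzyl ether being inert to the Grignard reagent.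

Step 2
Reactants: 5 [4-(benzyloxy)phenyl]acetic acid
Product: 7 2-[4-(benzyloxy)phenyl]-N-methoxy-N-methylacetamide, via acylimidazole 6 (not isolated)
Conditions: CDI, CH2Cl2, rt; then MeNHOMe·HCl, rt
Reagents that add atoms: N,O-dimethylhydroxylamine hydrochloride, CNOC.Cl (1,1′-carbonyldiimidazole, O=C(n1ccnc1)n1ccnc1, supplies only the imidazolyl group of intermediate 6)
Why: Weinreb amide formation through the acylimidazole (CDI coupling) is routine for arylacetic acids and uses no reagent that could touch the benzyl ether.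

Step 3
Reactants: 4 1-(benzyloxy)-2-(3-bromobut-3-en-1-yl)benzene; 7 2-[4-(benzyloxy)phenyl]-N-methoxy-N-methylacetamide
Product: 10 1-[4-(benzyloxy)phenyl]-5-[2-(benzyloxy)phenyl]-3-methylidenepentan-2-one, via alkenyllithium 8 (not isolated), via tetrahedral lithium adduct 9 (not isolated)
Conditions: t-BuLi (2.0 equiv), Et2O, −78 °C; then 7, THF, −78 to −20 °C; poured into cold aq. NH4Cl
Reagents that add atoms: none
Why: Bromine–lithium exchange gives the 1,1-disubstituted alkenyllithium, and its acyl substitution on the amide (Weinreb ketone synthesis) should stop at the chelated tetrahedral adduct, so the α-methylene ketone appears only on cold quench and cannot take up a second equivalent of organolithium.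

Step 4
Reactants: 10 1-[4-(benzyloxy)phenyl]-5-[2-(benzyloxy)phenyl]-3-methylidenepentan-2-one; 11 ethynylmagnesium bromide
Product: 13 6-[2-(benzyloxy)phenyl]-3-[4-(benzyloxy)benzyl]-4-methylidenehex-1-yn-3-yl 2,2-dimethylpropanoate (racemic), via bromomagnesium alkoxide 12 (not isolated)
Conditions: HC≡CMgBr, LaCl3·2LiCl, THF, −78 to 0 °C; then PivCl, DMAP (cat.), 0 to 40 °C
Reagents that add atoms: pivaloyl chloride, CC(C)(C)C(Cl)=O
Why: 1,2-Addition of the alkynyl Grignard reagent, which LaCl3·2LiCl should speed up relative to enolisation of the benzylic CH2 and to conjugate addition, gives the tertiary alkoxide, which is O-acylated in the same flask (alkoxide trapping with DMAP acyl transfer); the new stereocentre forms without control as a racemate and is erased in step 5.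

Step 5
Reactants: 13 6-[2-(benzyloxy)phenyl]-3-[4-(benzyloxy)benzyl]-4-methylidenehex-1-yn-3-yl 2,2-dimethylpropanoate; 14 carbon monoxide
Product: 17 2-[4-(benzyloxy)benzyl]-3-{2-[2-(benzyloxy)phenyl]ethyl}-5-hydroxyphenyl 2,2-dimethylpropanoate, via dienylketene 15 (not isolated), via cyclohexadienone 16 (not isolated)
Conditions: [Rh(CO)2Cl]2 (5 mol %), CO (1–10 atm), ClCH2CH2Cl, 80 °C
Reagents that add atoms: none
Why: This is the rhodium-catalysed carbonylative (5+1) benzannulation of a 3-acyloxy-1,4-enyne, a known reaction type used here with a fully substituted carbinol carbon: [Rh(CO)2Cl]2 binds the terminal alkyne, the pivalate carbonyl oxygen attacks the internal alkyne carbon, and the ester shifts from C4 to C3 through a dioxolenium alkenylrhodium species to give a rhodium vinylcarbene at C2 conjugated with C3=C4 and the C5=C6 methylidene group. CO inserts at the carbene carbon and becomes C1 of dienylketene 15 (free or still rhodium-bound), in which C2 and C5 are cis across C3=C4. Ring A closes by six-electron electrocyclisation forming C1–C6 (or the equivalent reductive elimination from an acyl rhodacycle) to dienone 16, which tautomerises to the phenol. No stereocentre is created, and the racemic carbinol centre of 13 becomes the planar C4. The step needs a 1,2- and not a 1,3-acyloxy shift, which the unsubstituted alkyne terminus favours, and CO capture before the carbene closes onto the alkene, which the CO atmosphere favours; the free hydroxyl then appears only on C1 while the hindered pivalate marks C3, so the two oxygens emerge differentiated.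

Step 6
Reactants: 17 2-[4-(benzyloxy)benzyl]-3-{2-[2-(benzyloxy)phenyl]ethyl}-5-hydroxyphenyl 2,2-dimethylpropanoate
Product: 18 2-[4-(benzyloxy)benzyl]-3-{2-[2-(benzyloxy)phenyl]ethyl}-5-methoxyphenyl 2,2-dimethylpropanoate
Conditions: CH3I, K2CO3, acetone, rt to 40 °C
Reagents that add atoms: iodomethane, CI
Why: Williamson methylation of the only free phenol under carbonate conditions should place the methyl group on the C1 oxygen alone, the hindered aryl pivalate being neither cleaved nor transferred by K2CO3 in acetone.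

Step 7
Reactants: 18 2-[4-(benzyloxy)benzyl]-3-{2-[2-(benzyloxy)phenyl]ethyl}-5-methoxyphenyl 2,2-dimethylpropanoate
Product: 19 2-[4-(benzyloxy)benzyl]-3-{2-[2-(benzyloxy)phenyl]ethyl}-5-methoxyphenol
Conditions: NaOCH3, CH3OH/THF, 50 °C; aq. NH4Cl
Reagents that add atoms: none
Why: Methanolysis (transesterification) of the aryl ester by methoxide expels the phenoxide as a good leaving group, while the benzyl and methyl ethers are inert to alkoxide.

Step 8
Reactants: 19 2-[4-(benzyloxy)benzyl]-3-{2-[2-(benzyloxy)phenyl]ethyl}-5-methoxyphenol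
Product: 20 2-(4-hydroxybenzyl)-3-[2-(2-hydroxyphenyl)ethyl]-5-methoxyphenol
Conditions: H2 (1 atm), Pd/C (10 wt % Pd), EtOAc/CH3OH, rt
Reagents that add atoms: none
Why: Catalytic hydrogenolysis (O-debenzylation) should cleave both aryl benzyl ethers, while the diarylmethane and bibenzyl C–C bonds and the aryl methyl ether are stable to hydrogen at one atmosphere and room temperature.

Compound list
1 | 2-(benzyloxy)benzyl chloride | ClCc1ccccc1OCc1ccccc1 | starting material
2 | 2,3-dibromoprop-1-ene | C=C(Br)CBr | starting material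
3 | [2-(benzyloxy)benzyl]magnesium chloride | Cl[Mg]Cc1ccccc1OCc1ccccc1 | intermediate
4 | 1-(benzyloxy)-2-(3-bromobut-3-en-1-yl)benzene | C=C(Br)CCc1ccccc1OCc1ccccc1 | intermediate
5 | [4-(benzyloxy)phenyl]acetic acid | OC(=O)Cc1ccc(OCc2ccccc2)cc1 | starting material
6 | 2-[4-(benzyloxy)phenyl]-1-(1H-imidazol-1-yl)ethan-1-one | O=C(Cc1ccc(OCc2ccccc2)cc1)n1ccnc1 | intermediate
7 | 2-[4-(benzyloxy)phenyl]-N-methoxy-N-methylacetamide | CON(C)C(=O)Cc1ccc(OCc2ccccc2)cc1 | intermediate
8 | {4-[2-(benzyloxy)phenyl]but-1-en-2-yl}lithium | [Li]C(=C)CCc1ccccc1OCc1ccccc1 | intermediate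
9 | lithium 1-[4-(benzyloxy)phenyl]-5-[2-(benzyloxy)phenyl]-2-[methoxy(methyl)amino]-3-methylidenepentan-2-olate (racemic) | [Li]OC(Cc1ccc(OCc2ccccc2)cc1)(N(C)OC)C(=C)CCc1ccccc1OCc1ccccc1 | intermediate
10 | 1-[4-(benzyloxy)phenyl]-5-[2-(benzyloxy)phenyl]-3-methylidenepentan-2-one | O=C(Cc1ccc(OCc2ccccc2)cc1)C(=C)CCc1ccccc1OCc1ccccc1 | intermediate
11 | ethynylmagnesium bromide | C#C[Mg]Br | starting material
12 | bromomagnesium 6-[2-(benzyloxy)phenyl]-3-[4-(benzyloxy)benzyl]-4-methylidenehex-1-yn-3-olate (racemic) | C#CC(O[Mg]Br)(Cc1ccc(OCc2ccccc2)cc1)C(=C)CCc1ccccc1OCc1ccccc1 | intermediate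
13 | 6-[2-(benzyloxy)phenyl]-3-[4-(benzyloxy)benzyl]-4-methylidenehex-1-yn-3-yl 2,2-dimethylpropanoate (racemic) | C#CC(OC(=O)C(C)(C)C)(Cc1ccc(OCc2ccccc2)cc1)C(=C)CCc1ccccc1OCc1ccccc1 | intermediate
14 | carbon monoxide | [C-]#[O+] | starting material
15 | (3E)-4-[4-(benzyloxy)benzyl]-5-{2-[2-(benzyloxy)phenyl]ethyl}-1-oxohexa-1,3,5-trien-3-yl 2,2-dimethylpropanoate (C2 and C5 cis) | O=C=C/C(OC(=O)C(C)(C)C)=C(/Cc1ccc(OCc2ccccc2)cc1)C(=C)CCc1ccccc1OCc1ccccc1 | intermediate
16 | 6-[4-(benzyloxy)benzyl]-5-{2-[2-(benzyloxy)phenyl]ethyl}-3-oxocyclohexa-1,5-dien-1-yl 2,2-dimethylpropanoate (cyclohexa-2,4-dienone tautomer of 17) | O=C1C=C(OC(=O)C(C)(C)C)C(Cc2ccc(OCc3ccccc3)cc2)=C(CCc2ccccc2OCc2ccccc2)C1 | intermediate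
17 | 2-[4-(benzyloxy)benzyl]-3-{2-[2-(benzyloxy)phenyl]ethyl}-5-hydroxyphenyl 2,2-dimethylpropanoate | Oc1cc(OC(=O)C(C)(C)C)c(Cc2ccc(OCc3ccccc3)cc2)c(CCc2ccccc2OCc2ccccc2)c1 | intermediate
18 | 2-[4-(benzyloxy)benzyl]-3-{2-[2-(benzyloxy)phenyl]ethyl}-5-methoxyphenyl 2,2-dimethylpropanoate | COc1cc(OC(=O)C(C)(C)C)c(Cc2ccc(OCc3ccccc3)cc2)c(CCc2ccccc2OCc2ccccc2)c1 | intermediate
19 | 2-[4-(benzyloxy)benzyl]-3-{2-[2-(benzyloxy)phenyl]ethyl}-5-methoxyphenol | COc1cc(O)c(Cc2ccc(OCc3ccccc3)cc2)c(CCc2ccccc2OCc2ccccc2)c1 | intermediate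
20 | 2-(4-hydroxybenzyl)-3-[2-(2-hydroxyphenyl)ethyl]-5-methoxyphenol | COc1cc(O)c(Cc2ccc(O)cc2)c(CCc2ccccc2O)c1 | target

Total step count: 8.
Longest linear sequence: 7 steps (steps 1, 3, 4, 5, 6, 7, 8, from compound 1); step 2 is a one-step side branch.

Steps most likely to fail

Step 5. The rhodium vinylcarbene may close onto the methylidene group before it captures CO, giving a five-membered ring. The ester may shift 1,3 to an allenyl pivalate. The tertiary allylic–propargylic C–O bond may ionise with loss of pivalic acid, since a fully substituted carbinol carbon lies at the limit of what this benzannulation is known to accept.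

The fallback gives up the de novo construction of ring A and buys it as an orsellinate; it sets out from 1 and rejoins the route only at the target 20. Purchased methyl 2-hydroxy-4-methoxy-6-methylbenzoate is benzylated (BnBr, K2CO3, DMF) to methyl 2-(benzyloxy)-4-methoxy-6-methylbenzoate F1. Lateral lithiation of its ring methyl group with LiN(i-Pr)2 in THF at −78 °C gives the benzylic lithium species {[3-(benzyloxy)-5-methoxy-2-(methoxycarbonyl)phenyl]methyl}lithium F2, which is alkylated with 1 to methyl 2-(benzyloxy)-6-{2-[2-(benzyloxy)phenyl]ethyl}-4-methoxybenzoate F3. Reduction with LiAlH4 should give (2-(benzyloxy)-6-{2-[2-(benzyloxy)phenyl]ethyl}-4-methoxyphenyl)methanol F4, and MnO2 in CH2Cl2 the aldehyde 2-(benzyloxy)-6-{2-[2-(benzyloxy)phenyl]ethyl}-4-methoxybenzaldehyde F5. Purchased 4-(benzyloxy)phenylmagnesium bromide then adds to give the racemic diarylmethanol (2-(benzyloxy)-6-{2-[2-(benzyloxy)phenyl]ethyl}-4-methoxyphenyl)[4-(benzyloxy)phenyl]methanol F6. Hydrogenolysis over Pd/C in EtOAc/AcOH should remove the three benzyl ethers and the doubly benzylic hydroxyl in one operation and deliver 20. The substitution pattern of ring A is fixed by the purchased arene, and each operation (lateral metalation of an ortho-toluate, Grignard addition, benzylic hydrogenolysis) is standard.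

Step 4. The acetylide may deprotonate the doubly activated benzylic CH2 of the ketone or add in conjugate fashion to the α-methylene ketone instead of adding 1,2, and O-acylation of the crowded tertiary alkoxide may stall.

The fallback reverses the order in which the carbinol carbon receives its substituents, so that the ketone attacked has no α-hydrogen; it sets out from 4 and returns at 13. Compound 4 is lithiated as in step 3 and the alkenyllithium 8 is added to purchased 3-(trimethylsilyl)prop-2-ynal to give 6-[2-(benzyloxy)phenyl]-4-methylidene-1-(trimethylsilyl)hex-1-yn-3-ol F7. MnO2 oxidises this alcohol to the cross-conjugated ketone 6-[2-(benzyloxy)phenyl]-4-methylidene-1-(trimethylsilyl)hex-1-yn-3-one F8. [4-(Benzyloxy)benzyl]magnesium chloride F9, made from 4-(benzyloxy)benzyl chloride and Mg in Et2O, should add 1,2 at −78 °C, as benzylic Grignard reagents normally do. This gives 6-[2-(benzyloxy)phenyl]-3-[4-(benzyloxy)benzyl]-4-methylidene-1-(trimethylsilyl)hex-1-yn-3-ol F10. The isolated alcohol is deprotonated with LiN(SiMe3)2 and acylated with PivCl to 6-[2-(benzyloxy)phenyl]-3-[4-(benzyloxy)benzyl]-4-methylidene-1-(trimethylsilyl)hex-1-yn-3-yl 2,2-dimethylpropanoate F11. K2CO3 in CH3OH removes the alkynyl silyl group without touching the tertiary pivalate and gives 13.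

Step 3. Proton transfer from the arylacetamide CH2 to the alkenyllithium would return both partners, and the N,O-dimethylhydroxylamine liberated on quench may add in conjugate fashion to the α-methylene ketone.

The fallback lowers the oxidation level of the electrophile and uses a non-basic organometallic; it sets out from 7 (and 4) and returns at 10. Amide 7 is reduced with i-Bu2AlH in THF at −78 °C to [4-(benzyloxy)phenyl]acetaldehyde F12, which is used at once. Alkenyllithium 8, made from 4 as before, is transmetalated with anhydrous CeCl3 at −78 °C to {4-[2-(benzyloxy)phenyl]but-1-en-2-yl}cerium dichloride F13. This reagent should add to the enolisable aldehyde without deprotonating it and give 1-[4-(benzyloxy)phenyl]-5-[2-(benzyloxy)phenyl]-3-methylidenepentan-2-ol F14. Dess–Martin periodinane in CH2Cl2 then oxidises the allylic alcohol to 10 in the absence of any amine.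

Further compounds
F1 | step 5 | methyl 2-(benzyloxy)-4-methoxy-6-methylbenzoate | COC(=O)c1c(C)cc(OC)cc1OCc1ccccc1
F2 | step 5 | {[3-(benzyloxy)-5-methoxy-2-(methoxycarbonyl)phenyl]methyl}lithium | [Li]Cc1cc(OC)cc(OCc2ccccc2)c1C(=O)OC
F3 | step 5 | methyl 2-(benzyloxy)-6-{2-[2-(benzyloxy)phenyl]ethyl}-4-methoxybenzoate | COC(=O)c1c(CCc2ccccc2OCc2ccccc2)cc(OC)cc1OCc1ccccc1
F4 | step 5 | (2-(benzyloxy)-6-{2-[2-(benzyloxy)phenyl]ethyl}-4-methoxyphenyl)methanol | OCc1c(CCc2ccccc2OCc2ccccc2)cc(OC)cc1OCc1ccccc1
F5 | step 5 | 2-(benzyloxy)-6-{2-[2-(benzyloxy)phenyl]ethyl}-4-methoxybenzaldehyde | O=Cc1c(CCc2ccccc2OCc2ccccc2)cc(OC)cc1OCc1ccccc1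
F6 | step 5 | (2-(benzyloxy)-6-{2-[2-(benzyloxy)phenyl]ethyl}-4-methoxyphenyl)[4-(benzyloxy)phenyl]methanol (racemic) | OC(c1ccc(OCc2ccccc2)cc1)c1c(CCc2ccccc2OCc2ccccc2)cc(OC)cc1OCc1ccccc1
F7 | step 4 | 6-[2-(benzyloxy)phenyl]-4-methylidene-1-(trimethylsilyl)hex-1-yn-3-ol (racemic) | C[Si](C)(C)C#CC(O)C(=C)CCc1ccccc1OCc1ccccc1
F8 | step 4 | 6-[2-(benzyloxy)phenyl]-4-methylidene-1-(trimethylsilyl)hex-1-yn-3-one | C[Si](C)(C)C#CC(=O)C(=C)CCc1ccccc1OCc1ccccc1
F9 | step 4 | [4-(benzyloxy)benzyl]magnesium chloride | Cl[Mg]Cc1ccc(OCc2ccccc2)cc1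
F10 | step 4 | 6-[2-(benzyloxy)phenyl]-3-[4-(benzyloxy)benzyl]-4-methylidene-1-(trimethylsilyl)hex-1-yn-3-ol (racemic) | C[Si](C)(C)C#CC(O)(Cc1ccc(OCc2ccccc2)cc1)C(=C)CCc1ccccc1OCc1ccccc1
F11 | step 4 | 6-[2-(benzyloxy)phenyl]-3-[4-(benzyloxy)benzyl]-4-methylidene-1-(trimethylsilyl)hex-1-yn-3-yl 2,2-dimethylpropanoate (racemic) | C[Si](C)(C)C#CC(OC(=O)C(C)(C)C)(Cc1ccc(OCc2ccccc2)cc1)C(=C)CCc1ccccc1OCc1ccccc1
F12 | step 3 | [4-(benzyloxy)phenyl]acetaldehyde | O=CCc1ccc(OCc2ccccc2)cc1
F13 | step 3 | {4-[2-(benzyloxy)phenyl]but-1-en-2-yl}cerium dichloride | Cl[Ce](Cl)C(=C)CCc1ccccc1OCc1ccccc1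
F14 | step 3 | 1-[4-(benzyloxy)phenyl]-5-[2-(benzyloxy)phenyl]-3-methylidenepentan-2-ol (racemic) | OC(Cc1ccc(OCc2ccccc2)cc1)C(=C)CCc1ccccc1OCc1ccccc1
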